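**Retrosynthetic overview**

1. The last operation is hydrogenolysis of a benzyl ether on the C6 oxygen of ring A; before it stands the (S)-isoflavan with ring B complete.
2. The plan rests on ring B: a free hydroxyl at C2' between C1' (bonded to C3 of the chroman) and the methoxy-bearing C3' and C4', with C5' and C6' unsubstituted. A 2,3-dimethoxy-4-alkenylcyclobutenone gives this pattern on ring expansion (C=O becomes C2'–OH, the two enol-ether carbons become C3' and C4'), so ring B is disconnected at C1'–C2'.
3. The cyclobutenone is cut at its C4–alkenyl bond into an (S)-(E)-alkenylstannane and 4-chloro-2,3-dimethoxycyclobutenone, the latter two steps from dimethyl squarate.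
4. The stannane comes from (R)-chroman-3-carboxylic acid by reduction, oxidation and chromium-mediated stannyl olefination; C3 is set by asymmetric hydrogenation of the 2H-chromene-3-carboxylic acid.
5. Ring order: ring A is bought as 2,3-dimethoxyphenol and oxygenated; the pyran ring (ring C) is closed by oxa-Michael/aldol condensation with acrolein; ring B is formed last.

Key step: step 14

Assumption: in step 6 the (S)-BINAP complex is taken, by analogy with (E)-2-alkyl-3-substituted acrylic acids, to give the (R)-acid; the sense is to be checked on the product and the (R)-ligand used if it proves opposite.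

**Route**

Step 1
Reactants: 1 2,3-dimethoxyphenol
Product: 2 2-hydroxy-3,4-dimethoxybenzaldehyde
Conditions: MgCl2, Et3N, (CH2O)n, MeCN, reflux; aq. HCl work-up
Reagents that add atoms: paraformaldehyde (formaldehyde source), C=O
Why: Magnesium-phenoxide-directed ortho-formylation (Casnati–Skattebøl) delivers formaldehyde to the only free ortho position, and a second equivalent of formaldehyde oxidises the benzylic alkoxide to the aldehyde.

Step 2
Reactants: 2 2-hydroxy-3,4-dimethoxybenzaldehyde
Product: 4 2,5-dihydroxy-3,4-dimethoxybenzaldehyde, via aryl sulfate 3 (not isolated)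
Conditions: K2S2O8, aq. KOH, 0 to 20 °C; then aq. HCl, 80 °C
Reagents that add atoms: potassium peroxodisulfate, [K+].[K+].[O-]S(=O)(=O)OOS(=O)(=O)[O-]
Why: Elbs persulfate oxidation: the phenoxide attacks the peroxide bond through its para carbon (C5, the only activated position left open, both ortho positions being substituted) to give aryl sulfate 3, which acid hydrolyses to the hydroquinone.

Step 3
Reactants: 4 2,5-dihydroxy-3,4-dimethoxybenzaldehyde
Product: 5 5-(benzyloxy)-2-hydroxy-3,4-dimethoxybenzaldehyde
Conditions: K2CO3 (2.2 equiv), BnBr (1.0 equiv), DMF, 0 °C to rt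
Reagents that add atoms: benzyl bromide, BrCc1ccccc1
Why: Williamson etherification of the dianion: the 5-phenoxide is neither conjugated with nor chelated to the formyl group and is the more nucleophilic oxygen, so one equivalent of benzyl bromide should alkylate O5 and leave the hydrogen-bonded 2-OH free.

Step 4
Reactants: 5 5-(benzyloxy)-2-hydroxy-3,4-dimethoxybenzaldehyde; 6 acrolein
Product: 7 6-(benzyloxy)-7,8-dimethoxy-2H-chromene-3-carbaldehyde
Conditions: K2CO3, 1,4-dioxane, reflux
Reagents that add atoms: none
Why: Domino oxa-Michael addition of the phenoxide to acrolein and intramolecular aldol condensation of the resulting enolate with the formyl group closes ring C as the 2H-chromene-3-carbaldehyde.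

Step 5
Reactants: 7 6-(benzyloxy)-7,8-dimethoxy-2H-chromene-3-carbaldehyde
Product: 8 6-(benzyloxy)-7,8-dimethoxy-2H-chromene-3-carboxylic acid
Conditions: NaClO2, NaH2PO4, 2-methyl-2-butene, t-BuOH/H2O, rt
Reagents that add atoms: sodium chlorite, [Na+].[O-]Cl=O
Why: Pinnick oxidation converts the enal into the acid without touching the alkene or the electron-rich ring, the hypochlorous acid formed being trapped by 2-methyl-2-butene.

Step 6
Reactants: 8 6-(benzyloxy)-7,8-dimethoxy-2H-chromene-3-carboxylic acid
Product: 9 (R)-6-(benzyloxy)-7,8-dimethoxychroman-3-carboxylic acid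
Conditions: Ru(OAc)2[(S)-BINAP] (1 mol %), H2 (30 atm), MeOH, 25 °C
Reagents that add atoms: none
Why: Noyori-type carboxylate-directed asymmetric hydrogenation of an α,β-unsaturated acid: the substrate binds ruthenium as its carboxylate and the BINAP ligand fixes the face to which both hydrogens are delivered, which sets C3; the benzyl ether is inert to the homogeneous catalyst and the crystalline acid can be enriched by recrystallisation.

Step 7
Reactants: 9 (R)-6-(benzyloxy)-7,8-dimethoxychroman-3-carboxylic acid
Product: 10 (S)-[6-(benzyloxy)-7,8-dimethoxychroman-3-yl]methanol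
Conditions: BH3·THF, THF, 0 °C to rt; H2O
Reagents that add atoms: none
Why: Borane reduction of a carboxylic acid via the acyloxyborane is chemoselective and non-basic, so C3 cannot epimerise (the descriptor changes only because the priorities change).

Step 8
Reactants: 10 (S)-[6-(benzyloxy)-7,8-dimethoxychroman-3-yl]methanol
Product: 11 (R)-6-(benzyloxy)-7,8-dimethoxychroman-3-carbaldehyde
Conditions: PhI(OAc)2, TEMPO (10 mol %), CH2Cl2, rt; used at once
Reagents that add atoms: none
Why: Oxoammonium (TEMPO) oxidation with PhI(OAc)2 as terminal oxidant stops at the aldehyde under base-free conditions, so the now enolisable C3 centre is not exposed to base.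

Step 9
Reactants: 12 dibromomethane; 13 tributyltin chloride
Product: 14 tributyl(dibromomethyl)stannane
Conditions: LiN(iPr)2, THF, −95 °C to rt
Reagents that add atoms: none
Why: Deprotonation of dibromomethane gives dibromomethyllithium, which is trapped at tin by displacement of chloride (carbenoid stannylation).

Step 10
Reactants: 11 (R)-6-(benzyloxy)-7,8-dimethoxychroman-3-carbaldehyde; 14 tributyl(dibromomethyl)stannane
Product: 15 tributyl{(E)-2-[(S)-6-(benzyloxy)-7,8-dimethoxychroman-3-yl]ethenyl}stannane
Conditions: CrCl2, LiI (lithium iodide), DMF/THF, rt, dark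
Reagents that add atoms: none
Why: Takai-type olefination in its stannyl (Hodgson) variant: divalent chromium converts the gem-dihalide into a geminal dichromium species that adds to the aldehyde and eliminates to the (E)-alkenylstannane under non-basic conditions that should leave C3 untouched.

Step 11
Reactants: 16 dimethyl squarate
Product: 17 4-hydroxy-2,3-dimethoxycyclobut-2-en-1-one (racemic)
Conditions: LiAlH(OtBu)3 (1.05 equiv), THF, −78 to −40 °C; pH 7 phosphate buffer
Reagents that add atoms: none
Why: 1,2-Monoreduction of one of the two equivalent squarate carbonyl groups by a bulky, mild hydride; the vinylogous ester that remains is much less electrophilic.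

Step 12
Reactants: 17 4-hydroxy-2,3-dimethoxycyclobut-2-en-1-one
Product: 18 4-chloro-2,3-dimethoxycyclobut-2-en-1-one (racemic, used at once)
Conditions: PPh3, CCl4, CH2Cl2, 0 °C to rt
Reagents that add atoms: carbon tetrachloride, ClC(Cl)(Cl)Cl
Why: Appel chlorination: the alkoxyphosphonium ion is displaced by chloride at C4, an SN2 reaction accelerated by the adjacent carbonyl, under neutral conditions that avoid acid-catalysed loss of methanol.

Step 13
Reactants: 15 tributyl{(E)-2-[(S)-6-(benzyloxy)-7,8-dimethoxychroman-3-yl]ethenyl}stannane; 18 4-chloro-2,3-dimethoxycyclobut-2-en-1-one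
Product: 19 4-{(E)-2-[(S)-6-(benzyloxy)-7,8-dimethoxychroman-3-yl]ethenyl}-2,3-dimethoxycyclobut-2-en-1-one (both epimers at C4 of the four-membered ring)
Conditions: Pd2(dba)3 (2.5 mol %), tri(2-furyl)phosphine (10 mol %), 1,4-dioxane, 45 °C; rapid filtration through silica
Reagents that add atoms: none
Why: Stille coupling of a 4-chlorocyclobutenone: zerovalent palladium adds oxidatively to the allylic, α-keto C–Cl bond, the alkenyl group is transferred from tin with retention of the (E) geometry, and reductive elimination at the less hindered C4 terminus gives the conjugated cyclobutenone (any 19 that already rearranges is simply carried into step 14).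

Step 14
Reactants: 19 4-{(E)-2-[(S)-6-(benzyloxy)-7,8-dimethoxychroman-3-yl]ethenyl}-2,3-dimethoxycyclobut-2-en-1-one
Product: 22 (S)-6-(benzyloxy)-3-(2-hydroxy-3,4-dimethoxyphenyl)-7,8-dimethoxychroman, via dienylketene 20 (not isolated), via cyclohexa-2,4-dienone 21 (not isolated)
Conditions: PhMe (0.02 M, degassed), 100 °C
Reagents that add atoms: none
Why: Thermal 4π conrotatory opening of the cyclobutenone C1–C4 bond gives dienylketene 20, whose 6π disrotatory electrocyclisation joins the ketene carbon to the alkene carbon bearing the chroman (the C1'–C2' bond) to give cyclohexa-2,4-dienone 21, and enolisation of 21 gives the phenol. The closest known reaction is the thermal rearrangement of 4-alkenylcyclobutenones, made by Stille coupling of 4-chlorocyclobutenones, to phenols (and of their 4-hydroxy analogues to hydroquinones). Ring B is closed by this 6π electrocyclic ring closure, a six-membered closure onto the sp carbon of the ketene. No stereocentre is formed: the C4 centre of 19 and the sp3 ring carbon of 21 both vanish on aromatisation, and C3 lies outside the pericyclic array and is not enolisable. The selectivity needed is inward rotation of the alkenyl group in the ring opening; because the opening is reversible, the outward rotamer recloses and the material should drain through the rotamer that can cyclise, while the (E)-alkene keeps the chroman away from the forming bond. The substitution pattern (OH at C2', methoxy groups at C3' and C4', hydrogen at C5' and C6') is fixed by the connectivity of 19 alone.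

Step 15
Reactants: 22 (S)-6-(benzyloxy)-3-(2-hydroxy-3,4-dimethoxyphenyl)-7,8-dimethoxychroman
Product: 23 (S)-3-(2-hydroxy-3,4-dimethoxyphenyl)-7,8-dimethoxychroman-6-ol
Conditions: H2 (1 atm), 10% Pd/C, EtOAc/MeOH, rt
Reagents that add atoms: none
Why: Heterogeneous hydrogenolysis of the benzyl aryl ether; the chroman C–O bonds, the methyl ethers and the C3 stereocentre are not affected.

**Compound list**

1 | 2,3-dimethoxyphenol | COc1cccc(O)c1OC | starting material
2 | 2-hydroxy-3,4-dimethoxybenzaldehyde | COc1ccc(C=O)c(O)c1OC | intermediate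
3 | potassium 5-formyl-4-hydroxy-2,3-dimethoxyphenyl sulfate | COc1c(OS(=O)(=O)[O-])cc(C=O)c(O)c1OC.[K+] | intermediate
4 | 2,5-dihydroxy-3,4-dimethoxybenzaldehyde | COc1c(O)cc(C=O)c(O)c1OC | intermediate
5 | 5-(benzyloxy)-2-hydroxy-3,4-dimethoxybenzaldehyde | COc1c(OCc2ccccc2)cc(C=O)c(O)c1OC | intermediate
6 | acrolein | C=CC=O | starting material
7 | 6-(benzyloxy)-7,8-dimethoxy-2H-chromene-3-carbaldehyde | O=CC1=Cc2cc(OCc3ccccc3)c(OC)c(OC)c2OC1 | intermediate
8 | 6-(benzyloxy)-7,8-dimethoxy-2H-chromene-3-carboxylic acid | OC(=O)C1=Cc2cc(OCc3ccccc3)c(OC)c(OC)c2OC1 | intermediate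
9 | (R)-6-(benzyloxy)-7,8-dimethoxychroman-3-carboxylic acid | OC(=O)[C@H]1COc2c(cc(OCc3ccccc3)c(OC)c2OC)C1 | intermediate
10 | (S)-[6-(benzyloxy)-7,8-dimethoxychroman-3-yl]methanol | OC[C@H]1COc2c(cc(OCc3ccccc3)c(OC)c2OC)C1 | intermediate
11 | (R)-6-(benzyloxy)-7,8-dimethoxychroman-3-carbaldehyde | O=C[C@H]1COc2c(cc(OCc3ccccc3)c(OC)c2OC)C1 | intermediate
12 | dibromomethane | BrCBr | starting material
13 | tributyltin chloride | CCCC[Sn](Cl)(CCCC)CCCC | starting material
14 | tributyl(dibromomethyl)stannane | CCCC[Sn](CCCC)(CCCC)C(Br)Br | intermediate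
15 | tributyl{(E)-2-[(S)-6-(benzyloxy)-7,8-dimethoxychroman-3-yl]ethenyl}stannane | CCCC[Sn](CCCC)(CCCC)/C=C/[C@H]1COc2c(cc(OCc3ccccc3)c(OC)c2OC)C1 | intermediate
16 | dimethyl squarate (3,4-dimethoxycyclobut-3-ene-1,2-dione) | COC1=C(OC)C(=O)C1=O | starting material
17 | 4-hydroxy-2,3-dimethoxycyclobut-2-en-1-one (racemic) | COC1=C(OC)C(=O)C1O | intermediate
18 | 4-chloro-2,3-dimethoxycyclobut-2-en-1-one (racemic) | COC1=C(OC)C(=O)C1Cl | intermediate
19 | 4-{(E)-2-[(S)-6-(benzyloxy)-7,8-dimethoxychroman-3-yl]ethenyl}-2,3-dimethoxycyclobut-2-en-1-one (both C4 epimers) | O=C1C(OC)=C(OC)C1/C=C/[C@H]1COc2c(cc(OCc3ccccc3)c(OC)c2OC)C1 | intermediate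
20 | (3E,5E)-6-[(S)-6-(benzyloxy)-7,8-dimethoxychroman-3-yl]-2,3-dimethoxyhexa-1,3,5-trien-1-one (dienylketene, ketene carbon and side-chain alkene cis across C3=C4) | O=C=C(OC)/C(OC)=C\C=C\[C@H]1COc2c(cc(OCc3ccccc3)c(OC)c2OC)C1 | intermediate
21 | 6-[(S)-6-(benzyloxy)-7,8-dimethoxychroman-3-yl]-2,3-dimethoxycyclohexa-2,4-dien-1-one (either epimer at C6) | O=C1C(OC)=C(OC)C=CC1[C@H]2COc3c(cc(OCc4ccccc4)c(OC)c3OC)C2 | intermediate
22 | (S)-6-(benzyloxy)-3-(2-hydroxy-3,4-dimethoxyphenyl)-7,8-dimethoxychroman | COc1ccc([C@H]2COc3c(cc(OCc4ccccc4)c(OC)c3OC)C2)c(O)c1OC | intermediate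
23 | (S)-3-(2-hydroxy-3,4-dimethoxyphenyl)-7,8-dimethoxychroman-6-ol | COc1ccc([C@H]2COc3c(cc(O)c(OC)c3OC)C2)c(O)c1OC | target

**Step count and risks**

Total steps: 15. Longest linear sequence: 12 (steps 1–8, 10, 13, 14, 15). Step 9 and steps 11–12 are side branches.

Steps most likely to fail:

1. Step 14 (key step). The 4π opening may strongly prefer outward rotation of the alkenyl group, giving the dienylketene geometry that cannot close. If its return to the cyclobutenone is slower than ketene dimerisation or capture by traces of water, the C1'–C2' bond is not formed. Fallback, from 15 and 16, returning at 22: tin–lithium exchange on 15 (n-BuLi, THF, −78 °C) and 1,2-addition of the alkenyllithium to dimethyl squarate 16 should give 4-{(E)-2-[(S)-6-(benzyloxy)-7,8-dimethoxychroman-3-yl]ethenyl}-4-hydroxy-2,3-dimethoxycyclobut-2-en-1-one F1. Heating F1 in toluene at reflux uses the established torquoselective rearrangement of 4-alkenyl-4-hydroxycyclobutenones, in which the hydroxyl rotates outward and the alkenyl group inward. It should give 2-[(S)-6-(benzyloxy)-7,8-dimethoxychroman-3-yl]-5,6-dimethoxybenzene-1,4-diol F2, handled under argon. The less hindered C5' hydroxyl of F2 is then triflated (PhNTf2, K2CO3, DMF, 0 °C) to 5-[(S)-6-(benzyloxy)-7,8-dimethoxychroman-3-yl]-4-hydroxy-2,3-dimethoxyphenyl trifluoromethanesulfonate F3. The triflate is removed by palladium-catalysed formate reduction (Pd(OAc)2, dppp, HCO2H, Et3N, DMF, 60 °C), which gives 22.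

2. Step 12. The C4 leaving group may ionise, with chloride attacking C2 and chloromethane being lost, so that the four-membered ring collapses to the cyclobutenedione during the Appel reaction or while 18 is handled. Fallback, from 17 (with 15), returning at 19: 17 is acylated (ClCO2Me, pyridine, CH2Cl2, −20 °C) to 2,3-dimethoxy-4-oxocyclobut-2-en-1-yl methyl carbonate F4, with no chloride present at the ionisable stage. F4 is coupled with 15 under zerovalent palladium (Pd2(dba)3, tri(2-furyl)phosphine, THF, 40 °C); decarboxylative ionisation releases methoxide, which activates the stannane, and the product is 19.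

3. Step 2. Conversion in the persulfate oxidation may be low, and the electron-rich hydroquinone may be over-oxidised in the alkaline medium. Fallback, from 1, returning at 5 (steps 1–3 are then not needed): 1 is oxidised at its free para position (O2, Co(salen), DMF, rt) to 2,3-dimethoxycyclohexa-2,5-diene-1,4-dione F5. F5 is reduced (Na2S2O4, H2O/EtOAc) to 2,3-dimethoxybenzene-1,4-diol F6. This symmetrical diol is monobenzylated (BnBr, one equivalent, K2CO3, acetone) to 4-(benzyloxy)-2,3-dimethoxyphenol F7. Ortho-formylation of F7 (MgCl2, Et3N, (CH2O)n, MeCN, reflux) at its only free ortho position gives 5.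

**Further compounds**

F1 | step 14 | 4-{(E)-2-[(S)-6-(benzyloxy)-7,8-dimethoxychroman-3-yl]ethenyl}-4-hydroxy-2,3-dimethoxycyclobut-2-en-1-one | COC1=C(OC)C(=O)C1(O)/C=C/[C@H]1COc2c(cc(OCc3ccccc3)c(OC)c2OC)C1
F2 | step 14 | 2-[(S)-6-(benzyloxy)-7,8-dimethoxychroman-3-yl]-5,6-dimethoxybenzene-1,4-diol | COc1c(O)cc([C@H]2COc3c(cc(OCc4ccccc4)c(OC)c3OC)C2)c(O)c1OC
F3 | step 14 | 5-[(S)-6-(benzyloxy)-7,8-dimethoxychroman-3-yl]-4-hydroxy-2,3-dimethoxyphenyl trifluoromethanesulfonate | COc1c(OS(=O)(=O)C(F)(F)F)cc([C@H]2COc3c(cc(OCc4ccccc4)c(OC)c3OC)C2)c(O)c1OC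
F4 | step 12 | 2,3-dimethoxy-4-oxocyclobut-2-en-1-yl methyl carbonate | COC(=O)OC1C(=O)C(OC)=C1OC
F5 | step 2 | 2,3-dimethoxycyclohexa-2,5-diene-1,4-dione | COC1=C(OC)C(=O)C=CC1=O
F6 | step 2 | 2,3-dimethoxybenzene-1,4-diol | COc1c(O)ccc(O)c1OC
F7 | step 2 | 4-(benzyloxy)-2,3-dimethoxyphenol | COc1c(O)ccc(OCc2ccccc2)c1OC
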